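## Retrosynthetic overview

1. Ring A (spiro dihydropyran) and the CO2H come last: the enol ether by cyclodehydration of a δ-hydroxy ketone, the acid by decarboxylative protonation of a ring D malonate.
2. The spiro quaternary carbon is grown from the bridging ketone of an 8-methyl-8-azabicyclo[4.3.1]decadienone (one-carbon homologation, hydroxymethylation, olefination).
3. Ring E comes from a [6+3] cycloaddition of the N-methyl azomethine ylide across the two α-carbons of a tricyclic tropone.
4. Rings B and D form together in an intramolecular oxyallyl cation–furan (4+3) cycloaddition; excision of the oxygen bridge then gives the tropone.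
5. Ring C is closed first by a B-alkyl Suzuki coupling on 3-bromofuran; the only external stereocontrol is a Mo-catalysed asymmetric allylic alkylation. Ring order: C, then B + D, then E, then A.

Ring letters: A = dihydropyran, B = seven-membered carbocycle, C = cyclopentene, D = cyclopentane bearing CO2H, E = N-methylpiperidine.

Assumption: the (S,S)-bis(picolinamide) ligand is taken to give the (R)-branched malonate 8, by analogy with 1-arylallyl carbonates; if the sense is the opposite, the (R,R)-ligand is used.

## Route

Step 1
Reactants: 1 3-bromofuran; 2 acrolein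
Product: 5 1-(3-bromofuran-2-yl)prop-2-en-1-yl methyl carbonate (racemic), via 3-bromo-2-furyllithium 3 (not isolated), via lithium allylic alkoxide 4 (not isolated)
Conditions: LiN(i-Pr)2, THF, −78 °C; 2, −78 °C; ClCO2Me, −78 → 0 °C
Reagents that add atoms: methyl chloroformate, COC(=O)Cl
Why: Regioselective C2 lithiation of 3-bromofuran (the α-position next to bromine), 1,2-addition to acrolein and O-acylation of the alkoxide; the carbinol centre is racemic and is erased on ionisation in step 2.

Step 2
Reactants: 5 1-(3-bromofuran-2-yl)prop-2-en-1-yl methyl carbonate; 6 dimethyl malonate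
Product: 8 dimethyl 2-[(1R)-1-(3-bromofuran-2-yl)prop-2-en-1-yl]propanedioate, via sodium dimethyl malonate 7 (not isolated)
Conditions: NaH, THF, 0 °C; then 5, Mo(CO)6 (10 mol %), (1S,2S)-N,N′-bis(pyridine-2-carbonyl)cyclohexane-1,2-diamine (15 mol %), toluene, 85 °C
Reagents that add atoms: none
Why: Trost molybdenum-catalysed asymmetric allylic alkylation, in which both enantiomers of 5 converge on one π-allyl complex and the malonate attacks the branched terminus, sets the (R) stereocentre that controls every later one.

Step 3
Reactants: 8 dimethyl 2-[(1R)-1-(3-bromofuran-2-yl)prop-2-en-1-yl]propanedioate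
Product: 10 dimethyl 2-[(6R)-5,6-dihydro-4H-cyclopenta[b]furan-6-yl]propanedioate, via B-alkyl-9-BBN adduct 9 (not isolated)
Conditions: 9-BBN-H, THF, 25 °C; then PdCl2(dppf) (5 mol %; dppf = 1,1′-bis(diphenylphosphino)ferrocene), K3PO4 (aq), DMF, 60 °C
Reagents that add atoms: none
Why: Anti-Markovnikov hydroboration of the vinyl group followed by intramolecular B-alkyl Suzuki–Miyaura coupling with the furyl bromide closes ring C; the stereocentre is not touched.

Step 4
Reactants: 10 dimethyl 2-[(6R)-5,6-dihydro-4H-cyclopenta[b]furan-6-yl]propanedioate; 11 methyl vinyl ketone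
Product: 12 dimethyl 2-[(6R)-5,6-dihydro-4H-cyclopenta[b]furan-6-yl]-2-(3-oxobutyl)propanedioate
Conditions: DBU (10 mol %), MeCN, 25 °C
Reagents that add atoms: none
Why: Base-catalysed Michael addition of the malonate C–H to the enone installs the four-carbon tether; no new stereocentre.

Step 5
Reactants: 12 dimethyl 2-[(6R)-5,6-dihydro-4H-cyclopenta[b]furan-6-yl]-2-(3-oxobutyl)propanedioate
Product: 14 dimethyl 2-(4-chloro-3-oxobutyl)-2-[(6R)-5,6-dihydro-4H-cyclopenta[b]furan-6-yl]propanedioate, via trimethylsilyl enol ether 13 (not isolated)
Conditions: LiN(SiMe3)2, Me3SiCl, THF, −78 °C; then N-chlorosuccinimide, THF, 0 °C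
Reagents that add atoms: N-chlorosuccinimide, O=C1CCC(=O)N1Cl
Why: Kinetic enolisation to the methyl side with in situ silylation (which also prevents Dieckmann closure onto the esters), then electrophilic chlorination of the silyl enol ether, which is far more nucleophilic than the furan; any regioisomeric chloride would give the same oxyallyl cation; no stereocentre.

Step 6
Reactants: 14 dimethyl 2-(4-chloro-3-oxobutyl)-2-[(6R)-5,6-dihydro-4H-cyclopenta[b]furan-6-yl]propanedioate
Product: 16 oxa-bridged tetracyclic keto diester (rings B C D plus oxygen bridge), via oxyallyl cation 15 (not isolated)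
Conditions: Et3N, CF3CH2OH, 25 °C, 0.01 M
Reagents that add atoms: none
Why: Föhlisch-type ionisation gives the 2-oxyallyl cation, which adds across the furan in an intramolecular (4+3) cycloaddition that forms ring B and ring D in one operation; the three-atom tether delivers it to the furan face carrying the side chain, and all new stereocentres are cleared in step 7, so the epimer ratio next to the ketone does not matter.

Step 7
Reactants: 16 oxa-bridged tetracyclic keto diester
Product: 18 tricyclic tropone diester (rings B C D), via ring-opened silyl ether 17 (not isolated)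
Conditions: Me3SiOTf, Et3N, CH2Cl2, 0 → 25 °C; 1 M HCl work-up
Reagents that add atoms: none
Why: Enol silane formation and β-cleavage of the oxygen bridge (E1cB-type ring opening), then loss of silanol with aromatisation to the tropone, a known way to unravel furan (4+3) adducts; the single stereocentre from step 2 is unchanged.

Step 8
Reactants: 18 tricyclic tropone diester; 19 sarcosine; 20 paraformaldehyde
Product: 22 tetracyclic amino ketone diester (rings B C D E; 8-methyl-8-azabicyclo[4.3.1]deca-2,4-dien-10-one core), via azomethine ylide 21 (not isolated)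
Conditions: toluene, 4 Å sieves, 100 °C
Reagents that add atoms: none
Why: Proposed new method: the non-stabilised N-methyl azomethine ylide from decarboxylative condensation adds as a four-electron, three-atom unit across the two α-carbons of the tropone in a thermally allowed ten-electron [6+3] cycloaddition (closest known reactions: metal-catalysed [6+3] of tropone with stabilised azomethine ylides and Pd–trimethylenemethane [6+3] with tropone), bonding first at the unsubstituted α-carbon and closing on the substituted one from the convex face opposite the pseudo-axial ester, which sets the quaternary carbon and the bridgehead CH in one event.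

Step 9
Reactants: 22 tetracyclic amino ketone diester; 23 (methoxymethyl)triphenylphosphonium chloride
Product: 26 bridge aldehyde (one-carbon homologue of 22), via methoxymethylene ylide 24 (not isolated), via methyl enol ether 25 (not isolated)
Conditions: KN(SiMe3)2, THF, 0 → 50 °C; then 2 M HCl, THF, 25 °C
Reagents that add atoms: water, O
Why: Wittig methoxymethylenation of the non-enolisable bridging ketone and acid hydrolysis of the enol ether give the homologous aldehyde; its α-centre is uncontrolled and is cleared by enolisation in step 10.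

Step 10
Reactants: 26 bridge aldehyde; 20 paraformaldehyde
Product: 27 α-hydroxymethyl aldehyde (quaternary bridge carbon)
Conditions: K2CO3 (0.3 equiv), MeOH, 40 °C
Reagents that add atoms: none
Why: Crossed aldol hydroxymethylation of the α-branched aldehyde, in which formaldehyde attacks the exocyclic enolate from the open face above the flat diene bridge rather than under the axial hydrogens of the piperidine chair (the reversible aldol favours the same isomer), sets the quaternary spiro carbon with CH2OH on the carbocycle side.

Step 11
Reactants: 27 α-hydroxymethyl aldehyde; 28 dimethyl (3-methyl-2-oxobutyl)phosphonate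
Product: 30 E-enone, via lithium phosphonate 29 (not isolated)
Conditions: LiCl, i-Pr2NEt, MeCN, 25 → 40 °C
Reagents that add atoms: none
Why: Masamune–Roush Horner–Wadsworth–Emmons olefination of the non-enolisable aldehyde under conditions too mild for retro-aldol gives the E-enone; no stereocentre.

Step 12
Reactants: 30 E-enone
Product: 32 spiro enol ether diester (rings A–E), via hydroxy ketone 31 (not isolated)
Conditions: H2 (4 atm), RhCl(PPh3)3 (10 mol %), benzene, 25 °C; then (+)-camphor-10-sulfonic acid (1.5 equiv), 4 Å sieves, 60 °C; Et3N quench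
Reagents that add atoms: none
Why: Homogeneous hydrogenation with RhCl(PPh3)3 reduces the two disubstituted alkenes (enone C=C and the cis end of the diene) but not the tetrasubstituted one, and the δ-hydroxy ketone then closes to its hemiketal and dehydrates under acid to the endocyclic enol ether of ring A; no new stereocentre.

Step 13
Reactants: 32 spiro enol ether diester
Product: 35 target acid CNP0237695.1, via dipotassium dicarboxylate 33 (not isolated), via malonic diacid 34 (not isolated)
Conditions: KOH, MeOH/H2O, 65 °C; AcOH to pH 6, 0 °C; evaporate; pyridine, 100 °C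
Reagents that add atoms: potassium hydroxide, [K+].[OH-]
Why: Saponification and thermal malonic acid decarboxylation, with the enediol protonated from the convex face (the side of the neighbouring ring-fusion hydrogen, away from the spiro-bearing bridge), the usual kinetic outcome that gives the cis acid required.

## Compound list

1 | 3-bromofuran | Brc1ccoc1 | starting material
2 | acrolein | C=CC=O | starting material
3 | (3-bromofuran-2-yl)lithium | [Li]c1occc1Br | intermediate
4 | lithium 1-(3-bromofuran-2-yl)prop-2-en-1-olate (racemic) | [Li+].[O-]C(C=C)c1occc1Br | intermediate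
5 | 1-(3-bromofuran-2-yl)prop-2-en-1-yl methyl carbonate (racemic) | C=CC(OC(=O)OC)c1occc1Br | intermediate
6 | dimethyl malonate | COC(=O)CC(=O)OC | starting material
7 | sodium dimethyl malonate | [Na+].COC(=O)[CH-]C(=O)OC | intermediate
8 | dimethyl 2-[(1R)-1-(3-bromofuran-2-yl)prop-2-en-1-yl]propanedioate | C=C[C@@H](c1occc1Br)C(C(=O)OC)C(=O)OC | intermediate
9 | B-alkyl-9-BBN adduct of 8 (boron on the terminal carbon) | COC(=O)C(C(=O)OC)[C@@H](CCB1C2CCCC1CCC2)c1occc1Br | intermediate
10 | dimethyl 2-[(6R)-5,6-dihydro-4H-cyclopenta[b]furan-6-yl]propanedioate | COC(=O)C(C(=O)OC)[C@H]1CCc2ccoc21 | intermediate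
11 | methyl vinyl ketone | CC(=O)C=C | starting material
12 | dimethyl 2-[(6R)-5,6-dihydro-4H-cyclopenta[b]furan-6-yl]-2-(3-oxobutyl)propanedioate | CC(=O)CCC(C(=O)OC)(C(=O)OC)[C@H]1CCc2ccoc21 | intermediate
13 | trimethylsilyl enol ether of 12 (terminal alkene) | C=C(O[Si](C)(C)C)CCC(C(=O)OC)(C(=O)OC)[C@H]1CCc2ccoc21 | intermediate
14 | dimethyl 2-(4-chloro-3-oxobutyl)-2-[(6R)-5,6-dihydro-4H-cyclopenta[b]furan-6-yl]propanedioate | ClCC(=O)CCC(C(=O)OC)(C(=O)OC)[C@H]1CCc2ccoc21 | intermediate
15 | 2-oxyallyl cation from 14 (zwitterion) | [CH2+]C([O-])=CCC(C(=O)OC)(C(=O)OC)[C@H]1CCc2ccoc21 | intermediate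
16 | oxa-bridged cycloadduct: 8-oxabicyclo[3.2.1]oct-6-en-3-one core carrying rings C and D; gem-dimethyl ester on ring D; oxygen bridge anti to the ring D bond; epimers at the CH α to the ketone | O=C1C[C@@H]2C=C3CC[C@H]4[C@]3(O2)C1CC4(C(=O)OC)C(=O)OC | intermediate
17 | ring-opened cycloheptadienone with tertiary trimethylsilyl ether at the former bridgehead | O=C1C=CC=C2CC[C@H]3[C@]2(O[Si](C)(C)C)C1CC3(C(=O)OC)C(=O)OC | intermediate
18 | tricyclic tropone: tropone ring B fused to rings C and D around one sp3 ring-fusion CH; gem-dimethyl ester on ring D | O=C1C=CC=C2CC[C@H]3C2=C1CC3(C(=O)OC)C(=O)OC | intermediate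
19 | sarcosine | CNCC(=O)O | starting material
20 | paraformaldehyde (formaldehyde source) | C=O | starting material
21 | N-methyl azomethine ylide | C=[N+](C)[CH2-] | intermediate
22 | [6+3] adduct: bridging ketone; N-methyl bridge on the face of the ring-fusion H; diene in ring B | O=C1[C@@H]2C=CC3=C4[C@H](CC3)C(C(=O)OC)(C(=O)OC)C[C@@]41CN(C)C2 | intermediate
23 | (methoxymethyl)triphenylphosphonium chloride | COC[P+](c1ccccc1)(c1ccccc1)c1ccccc1.[Cl-] | starting material
24 | (methoxymethylene)triphenylphosphorane | COC=P(c1ccccc1)(c1ccccc1)c1ccccc1 | intermediate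
25 | exocyclic methyl enol ether at the bridge carbon (E/Z mixture) | COC=C1[C@@H]2C=CC3=C4[C@H](CC3)C(C(=O)OC)(C(=O)OC)C[C@@]41CN(C)C2 | intermediate
26 | bridge aldehyde (epimers at the bridge CH) | O=CC1[C@@H]2C=CC3=C4[C@H](CC3)C(C(=O)OC)(C(=O)OC)C[C@@]41CN(C)C2 | intermediate
27 | α-hydroxymethyl aldehyde: CH2OH over the diene bridge; CHO over the piperidine | O=C[C@@]1(CO)[C@@H]2C=CC3=C4[C@H](CC3)C(C(=O)OC)(C(=O)OC)C[C@@]41CN(C)C2 | intermediate
28 | dimethyl (3-methyl-2-oxobutyl)phosphonate | COP(=O)(CC(=O)C(C)C)OC | starting material
29 | lithium salt of 28 (phosphonate carbanion) | [Li+].COP(=O)([CH-]C(=O)C(C)C)OC | intermediate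
30 | E-enone (isopropyl ketone side chain on the quaternary bridge carbon) | CC(C)C(=O)/C=C/[C@@]1(CO)[C@@H]2C=CC3=C4[C@H](CC3)C(C(=O)OC)(C(=O)OC)C[C@@]41CN(C)C2 | intermediate
31 | δ-hydroxy ketone (in equilibrium with its cyclic hemiketal); ring B now a monoene | CC(C)C(=O)CC[C@@]1(CO)[C@@H]2CCC3=C4[C@H](CC3)C(C(=O)OC)(C(=O)OC)C[C@@]41CN(C)C2 | intermediate
32 | spiro enol ether gem-dimethyl ester (rings A–E complete) | CC(C)C1=CC[C@@]2(CO1)[C@@H]1CCC3=C4[C@H](CC3)C(C(=O)OC)(C(=O)OC)C[C@@]42CN(C)C1 | intermediate
33 | dipotassium dicarboxylate of 32 | [K+].[K+].CC(C)C1=CC[C@@]2(CO1)[C@@H]1CCC3=C4[C@H](CC3)C(C(=O)[O-])(C(=O)[O-])C[C@@]42CN(C)C1 | intermediate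
34 | malonic diacid | CC(C)C1=CC[C@@]2(CO1)[C@@H]1CCC3=C4[C@H](CC3)C(C(=O)O)(C(=O)O)C[C@@]42CN(C)C1 | intermediate
35 | CNP0237695.1 | CC(C)C1=CC[C@@]2(CO1)[C@@H]1CCC3=C4[C@H](CC3)[C@H](C(=O)O)C[C@@]42CN(C)C1 | target

## Step count and risk

Total step count: 13. Longest linear sequence: 13 (fully linear from 3-bromofuran).

Steps most likely to fail:

Step 6. The cation comes from a mono-alkyl chloromethyl ketone and may be lost to solvent capture or Favorskii chemistry before it finds the furan. The fallback sets out from 14 and comes back at 16. Condensation of 14 with isopropylamine (TiCl4, Et3N, Et2O) gives the α-chloro ketimine F1. AgBF4 in CH2Cl2 abstracts chloride to give the nitrogen-stabilised 2-aminoallyl cation F2, which closes onto the furan in the same intramolecular (4+3) mode to the bridged iminium salt F3. Aqueous NaHCO3 hydrolysis returns ketone 16.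

Step 8. The ylide may prefer a [3+2] addition to the unsubstituted tropone double bond, or the closure that makes the quaternary carbon may be too slow. The fallback sets out from 18 and comes back at 22. LiBH(s-Bu)3 in THF at −78 °C adds hydride 1,8 at the unsubstituted α-carbon, and α-protonation (NH4Cl) gives the cyclohepta-3,5-dienone F4. A Robinson–Schöpf-type double Mannich condensation with MeNH2·HCl and aqueous formaldehyde in AcOH/MeOH passes through the mono-Mannich base F5, whose epimerisable α-centre lets the second Mannich closure take place at the ring-fusion α-carbon from the convex face, giving 22.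

Step 13. The decarboxylative protonation may give the wrong epimer at the acid-bearing carbon, or the enol ether may suffer during neutralisation. The fallback sets out from 32 and comes back at 35. Krapcho dealkoxycarbonylation (LiCl, H2O, DMSO, 150 °C) gives the methyl ester F6. LiN(i-Pr)2 at −78 °C converts it into the lithium enolate F7, and a quench with 2,6-di-tert-butyl-4-methylphenol delivers the proton from the convex face, returning F6 as the required epimer. Me3SnOH in 1,2-dichloroethane at 80 °C then cleaves the ester without epimerisation to give 35.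

Further compounds

F1 | step 6 | N-isopropyl α-chloro ketimine of 14 | ClCC(=NC(C)C)CCC(C(=O)OC)(C(=O)OC)[C@H]1CCc2ccoc21
F2 | step 6 | 2-(isopropylamino)allyl cation tetrafluoroborate | [CH2+]C(NC(C)C)=CCC(C(=O)OC)(C(=O)OC)[C@H]1CCc2ccoc21.F[B-](F)(F)F
F3 | step 6 | N-isopropyl iminium tetrafluoroborate of cycloadduct 16 | CC(C)[NH+]=C1C[C@@H]2C=C3CC[C@H]4[C@]3(O2)C1CC4(C(=O)OC)C(=O)OC.F[B-](F)(F)F
F4 | step 8 | tricyclic cyclohepta-3,5-dienone diester (1,8-dihydro derivative of 18; epimers at the CH α to the ketone) | O=C1CC=CC2=C3[C@H](CC2)C(C(=O)OC)(C(=O)OC)CC31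
F5 | step 8 | mono-Mannich base of F4 (methylaminomethyl on the CH2 α-carbon) | CNCC1C=CC2=C3[C@H](CC2)C(C(=O)OC)(C(=O)OC)CC3C1=O
F6 | step 13 | methyl ester of 35 | CC(C)C1=CC[C@@]2(CO1)[C@@H]1CCC3=C4[C@H](CC3)[C@H](C(=O)OC)C[C@@]42CN(C)C1
F7 | step 13 | lithium enolate of F6 | [Li+].CC(C)C1=CC[C@@]2(CO1)[C@@H]1CCC3=C4[C@H](CC3)C(=C([O-])OC)C[C@@]42CN(C)C1
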